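**Plan**

1. Numbering used below: C1 = CH2 on the furan next to the ester carbon, C2 = CH(OAc), C3=C4(CH3), C5 = CH2, C6=C7, C8(CH3)=C9, C10, C11 = CH2 on the second furan. The two furan rings are spectators throughout.
2. First cut, C5–C6. C5 is the CH2 terminus of the allyl unit C3=C4–C5 inside a 4-acetoxy-2-enyl system, and C6 is the unsubstituted sp2 end of the C6=C7–C8=C9 diene, so the bond is the allyl–alkenyl link of a 1,4-diene. It should form in one flask from a terminal 1,3-enyne (C6–C11), Cp2Zr(H)Cl and a 1-acetoxy-4-chloro-2-ene (C1–C5); the same operation creates the E C6=C7 olefin and gives the target itself.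
3. Further cuts: C3=C4 (cross-metathesis with methacrolein), C8=C9 (Wittig), C6 by one-carbon homologation of an enal, then both furan–CH2 bonds (furan-3-yllithium on oxetane, furan-3-ylmagnesium chloride on (S)-epichlorohydrin).
4. Forward: the C6–C11 enyne is grown from 3-bromofuran in 4 steps, the C1–C5 chloride in 7 steps, and the two chains are joined last. No ring is formed apart from a temporary epoxide.
5. Stereochemistry: C2 (S) comes from (S)-epichlorohydrin, whose C–O bond is never broken. E at C8=C9 comes from the stabilised ylide, E at C3=C4 from thermodynamic control in the metathesis, E at C6=C7 from syn-hydrozirconation.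

Key step: step 12

**Route**

Step 1
Reactants: 1 3-bromofuran; 2 oxetane
Product: 4 3-(furan-3-yl)propan-1-ol, via furan-3-yllithium 3 (not isolated)
Conditions: n-BuLi, THF, −78 °C; then 2, BF3·OEt2, −78 °C; aq. NH4Cl
Reagents that add atoms: none
Why: Bromine–lithium exchange at −78 °C gives furan-3-yllithium without migration of lithium to C2, and the BF3-promoted SN2 ring opening of oxetane by an aryllithium is a known way to attach a 3-hydroxypropyl chain.

Step 2
Reactants: 4 3-(furan-3-yl)propan-1-ol
Product: 5 3-(furan-3-yl)propanal
Conditions: Dess–Martin periodinane, CH2Cl2, 0 °C → rt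
Reagents that add atoms: none
Why: Dess–Martin oxidation of a primary alcohol stops at the aldehyde under near-neutral conditions that the oxidant- and acid-sensitive furan should tolerate.

Step 3
Reactants: 5 3-(furan-3-yl)propanal
Product: 6 (2E)-5-(furan-3-yl)-2-methylpent-2-enal
Conditions: Ph3P=C(CH3)CHO, toluene, 90 °C
Reagents that add atoms: 2-(triphenylphosphoranylidene)propanal, CC(C=O)=P(c1ccccc1)(c1ccccc1)c1ccccc1
Why: Wittig olefination with a formyl-stabilised ylide is under thermodynamic control and should give the E trisubstituted enal, which fixes the C8=C9 geometry of the target.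

Step 4
Reactants: 6 (2E)-5-(furan-3-yl)-2-methylpent-2-enal
Product: 7 3-[(3E)-4-methylhex-3-en-5-yn-1-yl]furan
Conditions: Me3SiCHN2, LiN(iPr)2, THF, −78 °C → rt; H2O
Reagents that add atoms: (trimethylsilyl)diazomethane, C[Si](C)(C)C=[N+]=[N-]
Why: Colvin rearrangement: the lithiated silyl diazomethane adds to the aldehyde, Peterson-type loss of lithium trimethylsilanolate and then of N2 leaves an alkylidene carbene, and its 1,2-hydrogen shift should give the terminal 1,3-enyne with the E olefin untouched.

Step 5
Reactants: 1 3-bromofuran; 8 (S)-epichlorohydrin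
Product: 10 (2S)-1-chloro-3-(furan-3-yl)propan-2-ol, via furan-3-ylmagnesium chloride 9 (not isolated)
Conditions: iPrMgCl·LiCl, THF, 0 °C → rt; then CuI (10 mol %), 8, −30 → 0 °C; aq. NH4Cl
Reagents that add atoms: none
Why: Bromine–magnesium exchange with the LiCl-activated isopropyl Grignard reagent gives the 3-furyl Grignard reagent, and its CuI-catalysed SN2 opening of the epoxide at the unsubstituted CH2 (the standard way to add aryl Grignard reagents to epichlorohydrin) outruns displacement of chloride and breaks no bond at the stereocentre, so the (S) configuration of 8 becomes the (S) carbinol centre that is C2 of the target.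

Step 6
Reactants: 10 (2S)-1-chloro-3-(furan-3-yl)propan-2-ol
Product: 11 (2S)-2-(furan-3-ylmethyl)oxirane
Conditions: aq. NaOH, Et2O, rt
Reagents that add atoms: none
Why: Intramolecular Williamson ether synthesis (3-exo-tet attack of the alkoxide on CH2Cl) closes the epoxide without breaking a bond at the stereocentre.

Step 7
Reactants: 11 (2S)-2-(furan-3-ylmethyl)oxirane
Product: 12 (2S)-1-(furan-3-yl)but-3-en-2-ol
Conditions: trimethylsulfonium iodide (excess), n-BuLi, THF, −10 °C → rt
Reagents that add atoms: trimethylsulfonium iodide, C[S+](C)C.[I-]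
Why: Epoxide-to-allylic-alcohol homologation with dimethylsulfonium methylide: the ylide opens the terminal epoxide at CH2 and the β-oxido sulfonium salt loses dimethyl sulfide by ylide-mediated elimination, which adds the vinyl carbon and leaves the carbinol centre untouched.

Step 8
Reactants: 12 (2S)-1-(furan-3-yl)but-3-en-2-ol
Product: 13 (2S)-1-(furan-3-yl)but-3-en-2-yl acetate
Conditions: Ac2O, pyridine, DMAP (cat.), CH2Cl2, 0 °C → rt
Reagents that add atoms: acetic anhydride, CC(=O)OC(C)=O
Why: DMAP-catalysed acylation installs the acetate of the target on oxygen with retention at C2 and protects the allylic alcohol from ruthenium-hydride isomerisation in the next step.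

Step 9
Reactants: 13 (2S)-1-(furan-3-yl)but-3-en-2-yl acetate
Product: 14 (2S,3E)-1-(furan-3-yl)-4-methyl-5-oxopent-3-en-2-yl acetate
Conditions: methacrolein (excess), second-generation Hoveyda–Grubbs catalyst [RuCl2(H2IMes)(=CH-C6H4-2-OiPr)] (5 mol %), CH2Cl2, 40 °C
Reagents that add atoms: methacrolein, CC(=C)C=O
Why: Olefin cross-metathesis of a terminal olefin with methacrolein, a partner that does not homodimerise, is a known route to 2-methyl-2-enals and should give the E isomer under thermodynamic control, which fixes the C3=C4 geometry while acetate and furan stay inert.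

Step 10
Reactants: 14 (2S,3E)-1-(furan-3-yl)-4-methyl-5-oxopent-3-en-2-yl acetate
Product: 15 (2S,3E)-1-(furan-3-yl)-5-hydroxy-4-methylpent-3-en-2-yl acetate
Conditions: NaBH4, CeCl3·7H2O, MeOH, −40 °C
Reagents that add atoms: none
Why: Luche reduction gives selective 1,2-reduction of the enal at low temperature, without conjugate reduction, acetate cleavage or elimination of the γ-acetoxy group.

Step 11
Reactants: 15 (2S,3E)-1-(furan-3-yl)-5-hydroxy-4-methylpent-3-en-2-yl acetate
Product: 17 (2S,3E)-5-chloro-1-(furan-3-yl)-4-methylpent-3-en-2-yl acetate, via allylic mesylate 16 (not isolated)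
Conditions: MsCl, 2,4,6-collidine, LiCl, DMF, 0 °C
Reagents that add atoms: lithium chloride, [Li+].[Cl-]; methanesulfonyl chloride, CS(=O)(=O)Cl (its chloride joins the same chloride pool)
Why: Mesylation of the primary allylic alcohol and SN2 displacement by chloride in the same flask should give the primary allylic chloride without allylic transposition or loss of olefin geometry, the secondary acetate being untouched.

Step 12
Reactants: 7 3-[(3E)-4-methylhex-3-en-5-yn-1-yl]furan; 17 (2S,3E)-5-chloro-1-(furan-3-yl)-4-methylpent-3-en-2-yl acetate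
Product: 19 (2S,3E,6E,8E)-1,11-di(furan-3-yl)-4,8-dimethylundeca-3,6,8-trien-2-yl acetate, via dienylzirconocene chloride 18 (not isolated)
Conditions: 7 (1.3 equiv), Cp2Zr(H)Cl (1.25 equiv), THF, rt; then 17 (1.0 equiv), Pd(PPh3)4 (5 mol %), THF, 0 °C → rt
Reagents that add atoms: none
Why: syn-Hydrozirconation of the terminal alkyne of 7 by Cp2Zr(H)Cl puts zirconium on the terminal carbon and fixes the C6=C7 olefin as E, while the trisubstituted olefin and the furans are left alone. Zerovalent palladium then inserts into the primary allylic C–Cl bond of 17 to give a syn π-allyl complex, the dienyl group passes from zirconium to palladium, and reductive elimination at the unsubstituted allyl terminus forms the C5–C6 bond. The closest known reaction type is the Negishi palladium-catalysed coupling of alkenylzirconium or alkenylaluminium reagents with allylic chlorides to give 1,4-dienes. No ring is closed and no new stereocentre is formed; C2 lies outside the π-allyl unit and is retained. The step needs chemoselectivity for the C–Cl bond over the secondary allylic C2–OAc bond, which the much faster ionisation of the chloride in a 1-acetoxy-4-chloro-2-ene should secure, and regioselectivity for C5 over C3, which the unsubstituted terminus secures. Retention of E at C3=C4 rests on the syn π-allyl coupling faster than it isomerises, and the absence of base should keep the skipped triene out of conjugation.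

**Compound list**

1 | 3-bromofuran | Brc1ccoc1 | starting material
2 | oxetane | C1COC1 | starting material
3 | furan-3-yllithium (formed in the flask) | [Li]c1ccoc1 | intermediate
4 | 3-(furan-3-yl)propan-1-ol | OCCCc1ccoc1 | intermediate
5 | 3-(furan-3-yl)propanal | O=CCCc1ccoc1 | intermediate
6 | (2E)-5-(furan-3-yl)-2-methylpent-2-enal | O=C/C(C)=C/CCc1ccoc1 | intermediate
7 | 3-[(3E)-4-methylhex-3-en-5-yn-1-yl]furan | C#C/C(C)=C/CCc1ccoc1 | intermediate
8 | (S)-epichlorohydrin, (2S)-2-(chloromethyl)oxirane | ClC[C@@H]1CO1 | starting material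
9 | furan-3-ylmagnesium chloride (formed in the flask as its LiCl complex) | Cl[Mg]c1ccoc1 | intermediate
10 | (2S)-1-chloro-3-(furan-3-yl)propan-2-ol | ClC[C@@H](O)Cc1ccoc1 | intermediate
11 | (2S)-2-(furan-3-ylmethyl)oxirane | C1[C@@H](O1)Cc1ccoc1 | intermediate
12 | (2S)-1-(furan-3-yl)but-3-en-2-ol | C=C[C@@H](O)Cc1ccoc1 | intermediate
13 | (2S)-1-(furan-3-yl)but-3-en-2-yl acetate | C=C[C@@H](OC(C)=O)Cc1ccoc1 | intermediate
14 | (2S,3E)-1-(furan-3-yl)-4-methyl-5-oxopent-3-en-2-yl acetate | O=C/C(C)=C/[C@@H](OC(C)=O)Cc1ccoc1 | intermediate
15 | (2S,3E)-1-(furan-3-yl)-5-hydroxy-4-methylpent-3-en-2-yl acetate | OC/C(C)=C/[C@@H](OC(C)=O)Cc1ccoc1 | intermediate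
16 | (2S,3E)-1-(furan-3-yl)-5-(methanesulfonyloxy)-4-methylpent-3-en-2-yl acetate (formed in the flask) | CS(=O)(=O)OC/C(C)=C/[C@@H](OC(C)=O)Cc1ccoc1 | intermediate
17 | (2S,3E)-5-chloro-1-(furan-3-yl)-4-methylpent-3-en-2-yl acetate | ClC/C(C)=C/[C@@H](OC(C)=O)Cc1ccoc1 | intermediate
18 | chlorobis(cyclopentadienyl)[(1E,3E)-6-(furan-3-yl)-3-methylhexa-1,3-dien-1-yl]zirconium (formed in the flask; C5H5 rings drawn σ-bonded) | Cl[Zr](/C=C/C(C)=C/CCc1ccoc1)(C1C=CC=C1)C1C=CC=C1 | intermediate
19 | (2S,3E,6E,8E)-1,11-di(furan-3-yl)-4,8-dimethylundeca-3,6,8-trien-2-yl acetate | CC(=O)O[C@H](/C=C(\C)C/C=C/C(C)=C/CCc1ccoc1)Cc1ccoc1 | target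

**Step count**

Total: 12 steps (4 to the enyne 7, 7 to the chloride 17, 1 to join them).
Longest linear sequence: 8 steps (steps 5–12, from 3-bromofuran and (S)-epichlorohydrin).

**Steps most likely to fail**

Step 12. What may go wrong: oxidative addition of zerovalent palladium into the secondary allylic acetate (loss of the ester, double coupling), syn/anti isomerisation of the π-allyl intermediate before the dienyl group arrives (erosion of the C3=C4 geometry), or slow zirconium-to-palladium transfer with protonolysis of the alkenylzirconium. Fallback: setting out from 7, Cp2Zr(H)Cl-catalysed hydroboration with pinacolborane (Et3N, CH2Cl2, rt) should give 2-[(1E,3E)-6-(furan-3-yl)-3-methylhexa-1,3-dien-1-yl]-4,4,5,5-tetramethyl-1,3,2-dioxaborolane F1, an isolable nucleophile free of Lewis-acidic metal. Suzuki–Miyaura coupling of F1 with 17 (Pd(PPh3)4, CsF, THF, 50 °C) comes back to the route at 19.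

Step 9. What may go wrong: slow turnover at the hindered allylic acetate, decomposition of the ruthenium carbene, double-bond migration or incomplete E selectivity. Fallback: setting out from 13, Lemieux–Johnson cleavage (OsO4 cat., NaIO4, 2,6-lutidine, dioxane/H2O, 0 °C) should pass through (2S)-1-(furan-3-yl)-3,4-dihydroxybutan-2-yl acetate F2 to (2S)-1-(furan-3-yl)-3-oxopropan-2-yl acetate F3. Wittig olefination of crude F3 with 2-(triphenylphosphoranylidene)propanal (toluene, 60 °C) comes back to the route at 14.

Step 4. What may go wrong: conjugate addition of the lithiated diazo reagent to the enal, side reactions of the carbene, or loss of the volatile enyne on isolation. Fallback: setting out from 6, Corey–Fuchs homologation with CBr4/PPh3 (CH2Cl2, 0 °C) should give 3-[(3E)-6,6-dibromo-4-methylhexa-3,5-dien-1-yl]furan F4. Treatment of F4 with n-BuLi (2 equiv, THF, −78 °C) and then H2O comes back to the route at 7.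

**Further compounds**

F1 | step 12 | 2-[(1E,3E)-6-(furan-3-yl)-3-methylhexa-1,3-dien-1-yl]-4,4,5,5-tetramethyl-1,3,2-dioxaborolane | CC1(C)OB(/C=C/C(C)=C/CCc2ccoc2)OC1(C)C
F2 | step 9 | (2S)-1-(furan-3-yl)-3,4-dihydroxybutan-2-yl acetate | OCC(O)[C@@H](OC(C)=O)Cc1ccoc1
F3 | step 9 | (2S)-1-(furan-3-yl)-3-oxopropan-2-yl acetate | O=C[C@@H](OC(C)=O)Cc1ccoc1
F4 | step 4 | 3-[(3E)-6,6-dibromo-4-methylhexa-3,5-dien-1-yl]furan | BrC(Br)=C/C(C)=C/CCc1ccoc1
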